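**Retrosynthetic overview**
- Target ⇒ its 7,4'-bis-TBS ether; one global desilylation at the end.
- Key disconnection C3–C4: the ring-A aldehyde carbon is used as an acyl anion (chiral triazolylidene, Breslow intermediate) that attacks the aliphatic aldehyde of a racemic, base-labile α-aryloxy-α-aryl acetaldehyde. This one step closes ring C and sets C2 and C3 by dynamic kinetic resolution.
- The dialdehyde ⇒ ring-A salicylaldehyde phenol + ring-B mandelate (O1–C2 ether by Mitsunobu reaction, then reduction/oxidation to the dialdehyde).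
- Ring-A piece ⇒ 2,4-dihydroxybenzaldehyde + prenyl bromide; ring-B piece ⇒ 4-bromophenol + 2 prenyl bromide + ethyl glyoxylate.
- Ring order: rings A and B are bought as benzene rings; ring C is the only ring made, in the penultimate step.

Abbreviations: prenyl = 3-methylbut-2-en-1-yl; TBS = tert-butyldimethylsilyl.

The enantiomer of the triazolium catalyst that gives the (2R,3R) series is chosen by trial, from the sense that the first run shows.

**Step 1**
Reactants: 1 2,4-dihydroxybenzaldehyde; 2 prenyl bromide (1-bromo-3-methylbut-2-ene)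
Product: 3 2,4-dihydroxy-3-(3-methylbut-2-en-1-yl)benzaldehyde
Conditions: KOH (10% aq), 0 °C to rt
Reagents that add atoms: none
Why: Direct C-prenylation of a resorcinol-type phenoxide; in water the dianion is alkylated on carbon at C3 between the two oxygens, in modest yield (about 30%) with the 5-prenyl and O-prenyl by-products removed by chromatography.

**Step 2**
Reactants: 3 2,4-dihydroxy-3-(3-methylbut-2-en-1-yl)benzaldehyde
Product: 4 4-(tert-butyldimethylsilyloxy)-2-hydroxy-3-(3-methylbut-2-en-1-yl)benzaldehyde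
Conditions: TBSCl (1.05 equiv), imidazole, CH2Cl2, 0 °C
Reagents that add atoms: tert-butyldimethylsilyl chloride, CC(C)(C)[Si](C)(C)Cl
Why: Regioselective silyl ether formation; the 2-OH is tied up in a hydrogen bond to the aldehyde, so only the 4-OH reacts.

**Step 3**
Reactants: 5 4-bromophenol; 2 prenyl bromide (2.2 equiv)
Product: 6 4-bromo-2,6-bis(3-methylbut-2-en-1-yl)phenol
Conditions: NaH (2.2 equiv), toluene, 0 °C to rt
Reagents that add atoms: none
Why: ortho-Selective C-alkylation of a sodium phenoxide tight ion pair in a non-polar solvent (para position blocked by Br), run twice in one flask; SN2 attack at the primary carbon gives linear prenyl groups in moderate yield.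

**Step 4**
Reactants: 6 4-bromo-2,6-bis(3-methylbut-2-en-1-yl)phenol
Product: 7 [4-bromo-2,6-bis(3-methylbut-2-en-1-yl)phenoxy](tert-butyl)dimethylsilane
Conditions: TBSCl, imidazole, DMF, 40 °C
Reagents that add atoms: tert-butyldimethylsilyl chloride, CC(C)(C)[Si](C)(C)Cl
Why: Silyl ether formation on the hindered phenol masks the acidic OH before the organolithium step.

**Step 5**
Reactants: 7 [4-bromo-2,6-bis(3-methylbut-2-en-1-yl)phenoxy](tert-butyl)dimethylsilane; 8 ethyl glyoxylate (ethyl 2-oxoacetate, freshly cracked)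
Product: 10 racemic ethyl 2-[4-(tert-butyldimethylsilyloxy)-3,5-bis(3-methylbut-2-en-1-yl)phenyl]-2-hydroxyacetate, via aryllithium 9 (not isolated)
Conditions: nBuLi, THF, −78 °C; then 8 (2 equiv), −78 °C; aq NH4Cl
Reagents that add atoms: none
Why: Bromine–lithium exchange followed by 1,2-addition of the aryllithium to the aldehyde of ethyl glyoxylate (far more electrophilic than its ester); the new stereocentre is deliberately left racemic because it is reset in step 9.

**Step 6**
Reactants: 4 4-(tert-butyldimethylsilyloxy)-2-hydroxy-3-(3-methylbut-2-en-1-yl)benzaldehyde; 10 racemic ethyl 2-[4-(tert-butyldimethylsilyloxy)-3,5-bis(3-methylbut-2-en-1-yl)phenyl]-2-hydroxyacetate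
Product: 11 racemic ethyl 2-[5-(tert-butyldimethylsilyloxy)-2-formyl-6-(3-methylbut-2-en-1-yl)phenoxy]-2-[4-(tert-butyldimethylsilyloxy)-3,5-bis(3-methylbut-2-en-1-yl)phenyl]acetate
Conditions: PPh3, DIAD, THF, 0 °C to rt
Reagents that add atoms: none
Why: Mitsunobu etherification; the acidic salicylaldehyde-type phenol (pKa about 8) displaces the activated benzylic α-ester hydroxyl by SN2 to form the O1–C2 bond, with the configuration at C2 irrelevant at this stage.

**Step 7**
Reactants: 11 racemic ethyl 2-[5-(tert-butyldimethylsilyloxy)-2-formyl-6-(3-methylbut-2-en-1-yl)phenoxy]-2-[4-(tert-butyldimethylsilyloxy)-3,5-bis(3-methylbut-2-en-1-yl)phenyl]acetate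
Product: 12 racemic 2-[5-(tert-butyldimethylsilyloxy)-2-(hydroxymethyl)-6-(3-methylbut-2-en-1-yl)phenoxy]-2-[4-(tert-butyldimethylsilyloxy)-3,5-bis(3-methylbut-2-en-1-yl)phenyl]ethan-1-ol
Conditions: iBu2AlH (5 equiv), CH2Cl2, −78 to 0 °C; aq KNaC4H4O6
Reagents that add atoms: none
Why: Hydride reduction of the ester and the aldehyde to the diol, which brings both carbons to one oxidation level; aryl silyl ethers and trisubstituted alkenes are inert to the reagent.

**Step 8**
Reactants: 12 racemic 2-[5-(tert-butyldimethylsilyloxy)-2-(hydroxymethyl)-6-(3-methylbut-2-en-1-yl)phenoxy]-2-[4-(tert-butyldimethylsilyloxy)-3,5-bis(3-methylbut-2-en-1-yl)phenyl]ethan-1-ol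
Product: 13 racemic 4-(tert-butyldimethylsilyloxy)-2-{1-[4-(tert-butyldimethylsilyloxy)-3,5-bis(3-methylbut-2-en-1-yl)phenyl]-2-oxoethoxy}-3-(3-methylbut-2-en-1-yl)benzaldehyde
Conditions: Dess–Martin periodinane (3 equiv), CH2Cl2, 0 °C to rt; short silica plug, used at once
Reagents that add atoms: none
Why: Dess–Martin oxidation of the benzylic and the aliphatic primary alcohol under non-basic conditions gives the dialdehyde without touching alkenes or silyl ethers; the enolisable α-aryloxy aldehyde is not stored.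

**Step 9**
Reactants: 13 racemic 4-(tert-butyldimethylsilyloxy)-2-{1-[4-(tert-butyldimethylsilyloxy)-3,5-bis(3-methylbut-2-en-1-yl)phenyl]-2-oxoethoxy}-3-(3-methylbut-2-en-1-yl)benzaldehyde
Product: 16 (2R,3R)-7-(tert-butyldimethylsilyloxy)-2-[4-(tert-butyldimethylsilyloxy)-3,5-bis(3-methylbut-2-en-1-yl)phenyl]-3-hydroxy-8-(3-methylbut-2-en-1-yl)chroman-4-one, via enol tautomer 14 (not isolated), via Breslow intermediate 15 (not isolated)
Conditions: cis-2-(pentafluorophenyl)-5a,10b-dihydro-4H,6H-indeno[2,1-b][1,2,4]triazolo[4,3-d][1,4]oxazin-2-ium tetrafluoroborate (15 mol %, the one enantiomer that delivers (2R,3R)-16), Et3N (1 equiv), toluene (0.02 mol/L), 25 °C, argon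
Reagents that add atoms: none
Why: Proposed new method: dynamic kinetic asymmetric intramolecular crossed benzoin reaction; the triazolylidene adds to the aromatic aldehyde (the aliphatic one is α,α-disubstituted and a poor acyl donor) to give Breslow intermediate 15, an acyl anion equivalent, which attacks the Si face of the aliphatic aldehyde in a 6-exo chair-like transition state with the C2 aryl group equatorial (new C3 = R), so only (R)-13 cyclises quickly while (S)-13 is returned through enol 14 by the amine, and C3, the one epimerisable centre of the product, rests in the trans diequatorial arrangement to give (2R,3R); the closest known chemistry is the carbene-catalysed enantioselective aldehyde–ketone crossed benzoin cyclisation to 3-hydroxychroman-4-ones and carbene-catalysed benzoin reactions that resolve base-labile α-stereocentres dynamically.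

**Step 10**
Reactants: 16 (2R,3R)-7-(tert-butyldimethylsilyloxy)-2-[4-(tert-butyldimethylsilyloxy)-3,5-bis(3-methylbut-2-en-1-yl)phenyl]-3-hydroxy-8-(3-methylbut-2-en-1-yl)chroman-4-one
Product: 17 (2R,3R)-3,7-dihydroxy-2-[4-hydroxy-3,5-bis(3-methylbut-2-en-1-yl)phenyl]-8-(3-methylbut-2-en-1-yl)chroman-4-one (CNP0316331.1)
Conditions: Bu4NF (2.4 equiv), AcOH (2.4 equiv), THF, 0 °C
Reagents that add atoms: none
Why: Fluoride cleavage of both aryl silyl ethers, buffered with acetic acid so that no free phenoxide can open ring C or epimerise C2/C3; the prenyl groups are untouched and no stereocentre is involved.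

**Compound list**
1 | 2,4-dihydroxybenzaldehyde | O=Cc1ccc(O)cc1O | starting material
2 | prenyl bromide (1-bromo-3-methylbut-2-ene) | CC(C)=CCBr | starting material
3 | 2,4-dihydroxy-3-(3-methylbut-2-en-1-yl)benzaldehyde | O=Cc1ccc(O)c(CC=C(C)C)c1O | intermediate
4 | 4-(tert-butyldimethylsilyloxy)-2-hydroxy-3-(3-methylbut-2-en-1-yl)benzaldehyde | O=Cc1ccc(O[Si](C)(C)C(C)(C)C)c(CC=C(C)C)c1O | intermediate
5 | 4-bromophenol | Oc1ccc(Br)cc1 | starting material
6 | 4-bromo-2,6-bis(3-methylbut-2-en-1-yl)phenol | CC(C)=CCc1cc(Br)cc(CC=C(C)C)c1O | intermediate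
7 | [4-bromo-2,6-bis(3-methylbut-2-en-1-yl)phenoxy](tert-butyl)dimethylsilane | CC(C)=CCc1cc(Br)cc(CC=C(C)C)c1O[Si](C)(C)C(C)(C)C | intermediate
8 | ethyl glyoxylate | CCOC(=O)C=O | starting material
9 | [4-(tert-butyldimethylsilyloxy)-3,5-bis(3-methylbut-2-en-1-yl)phenyl]lithium | [Li]c1cc(CC=C(C)C)c(O[Si](C)(C)C(C)(C)C)c(CC=C(C)C)c1 | intermediate
10 | racemic ethyl 2-[4-(tert-butyldimethylsilyloxy)-3,5-bis(3-methylbut-2-en-1-yl)phenyl]-2-hydroxyacetate | CCOC(=O)C(O)c1cc(CC=C(C)C)c(O[Si](C)(C)C(C)(C)C)c(CC=C(C)C)c1 | intermediate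
11 | racemic ethyl 2-[5-(tert-butyldimethylsilyloxy)-2-formyl-6-(3-methylbut-2-en-1-yl)phenoxy]-2-[4-(tert-butyldimethylsilyloxy)-3,5-bis(3-methylbut-2-en-1-yl)phenyl]acetate | CCOC(=O)C(Oc1c(C=O)ccc(O[Si](C)(C)C(C)(C)C)c1CC=C(C)C)c1cc(CC=C(C)C)c(O[Si](C)(C)C(C)(C)C)c(CC=C(C)C)c1 | intermediate
12 | racemic 2-[5-(tert-butyldimethylsilyloxy)-2-(hydroxymethyl)-6-(3-methylbut-2-en-1-yl)phenoxy]-2-[4-(tert-butyldimethylsilyloxy)-3,5-bis(3-methylbut-2-en-1-yl)phenyl]ethan-1-ol | OCC(Oc1c(CO)ccc(O[Si](C)(C)C(C)(C)C)c1CC=C(C)C)c1cc(CC=C(C)C)c(O[Si](C)(C)C(C)(C)C)c(CC=C(C)C)c1 | intermediate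
13 | racemic 4-(tert-butyldimethylsilyloxy)-2-{1-[4-(tert-butyldimethylsilyloxy)-3,5-bis(3-methylbut-2-en-1-yl)phenyl]-2-oxoethoxy}-3-(3-methylbut-2-en-1-yl)benzaldehyde | O=CC(Oc1c(C=O)ccc(O[Si](C)(C)C(C)(C)C)c1CC=C(C)C)c1cc(CC=C(C)C)c(O[Si](C)(C)C(C)(C)C)c(CC=C(C)C)c1 | intermediate
14 | enol tautomer of 13 (achiral; alkene geometry not defined) | OC=C(Oc1c(C=O)ccc(O[Si](C)(C)C(C)(C)C)c1CC=C(C)C)c1cc(CC=C(C)C)c(O[Si](C)(C)C(C)(C)C)c(CC=C(C)C)c1 | intermediate
15 | Breslow intermediate: aminoenol from the ring-A aldehyde of (R)-13 and the cis-fused triazolylidene (one enantiomer; the SMILES omits the stereocentres of the catalyst) | O=C[C@H](Oc1c(C(O)=C2N(c3c(F)c(F)c(F)c(F)c3F)N=C3COC4Cc5ccccc5C4N23)ccc(O[Si](C)(C)C(C)(C)C)c1CC=C(C)C)c1cc(CC=C(C)C)c(O[Si](C)(C)C(C)(C)C)c(CC=C(C)C)c1 | intermediate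
16 | (2R,3R)-7-(tert-butyldimethylsilyloxy)-2-[4-(tert-butyldimethylsilyloxy)-3,5-bis(3-methylbut-2-en-1-yl)phenyl]-3-hydroxy-8-(3-methylbut-2-en-1-yl)chroman-4-one | CC(C)=CCc1cc([C@H]2Oc3c(ccc(O[Si](C)(C)C(C)(C)C)c3CC=C(C)C)C(=O)[C@@H]2O)cc(CC=C(C)C)c1O[Si](C)(C)C(C)(C)C | intermediate
17 | (2R,3R)-3,7-dihydroxy-2-[4-hydroxy-3,5-bis(3-methylbut-2-en-1-yl)phenyl]-8-(3-methylbut-2-en-1-yl)chroman-4-one (CNP0316331.1) | CC(C)=CCc1cc([C@H]2Oc3c(ccc(O)c3CC=C(C)C)C(=O)[C@@H]2O)cc(CC=C(C)C)c1O | target

**Step count**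
Total: 10 steps. Longest linear sequence: 8 steps (steps 3, 4, 5, 6, 7, 8, 9, 10 from 4-bromophenol); the ring-A branch (steps 1, 2) joins at step 6.

**Three steps most likely to fail**

Step 9 (carbene-catalysed cyclisation with dynamic kinetic resolution). The step is unprecedented on an aldehyde–aldehyde substrate of this kind. The carbene may add to the aliphatic aldehyde and expel the aryloxide (internal redox), the regioisomeric 4-hydroxychroman-3-one may form, or racemisation of 13 may be too slow for high ee. The fallback separates ring closure from stereocontrol; it sets out from 13 and comes back at 16. Dialdehyde 13 is cyclised with an achiral thiazolylidene, which favours aryl aldehydes as acyl donors towards α-branched aliphatic aldehydes (3-benzyl-5-(2-hydroxyethyl)-4-methylthiazolium chloride, Et3N, THF, 50 °C). After equilibration at C3 this gives racemic trans-7-(tert-butyldimethylsilyloxy)-2-[4-(tert-butyldimethylsilyloxy)-3,5-bis(3-methylbut-2-en-1-yl)phenyl]-3-hydroxy-8-(3-methylbut-2-en-1-yl)chroman-4-one F1. Lipase kinetic resolution follows (Burkholderia cepacia lipase, vinyl acetate, toluene, 40 °C, about 50% conversion), in analogy to the resolution of trans-2-arylcycloalkanols. The enzyme preparation is chosen by screening so that the (2S,3S) alcohol reacts and is removed as (2S,3S)-7-(tert-butyldimethylsilyloxy)-2-[4-(tert-butyldimethylsilyloxy)-3,5-bis(3-methylbut-2-en-1-yl)phenyl]-8-(3-methylbut-2-en-1-yl)-4-oxochroman-3-yl acetate F2. The unreacted (2R,3R) alcohol is 16.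

Step 6 (Mitsunobu etherification). The phenol of 4 is flanked by the formyl and prenyl groups and is internally hydrogen-bonded, so coupling with a secondary benzylic alcohol may stall and the hydrazide may be alkylated instead. The fallback replaces the redox condensation by a phenoxide SN2 alkylation; it sets out from 10 and comes back at 11. Mandelate 10 is converted (CBr4, PPh3, CH2Cl2, 0 °C) into racemic ethyl 2-bromo-2-[4-(tert-butyldimethylsilyloxy)-3,5-bis(3-methylbut-2-en-1-yl)phenyl]acetate F3. This very reactive benzylic α-bromo ester alkylates phenol 4 (K2CO3, dry acetone, rt) to give 11.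

Step 5 (aryllithium plus ethyl glyoxylate). The reagent is partly polymeric, and double addition or proton transfer can cut the yield. The fallback acylates first and reduces afterwards; it sets out from 7 and comes back at 10. Bromide 7 is lithiated as before (through aryllithium 9) and added to excess diethyl oxalate (THF, −78 °C) to give ethyl 2-[4-(tert-butyldimethylsilyloxy)-3,5-bis(3-methylbut-2-en-1-yl)phenyl]-2-oxoacetate F4. Chemoselective ketone reduction (NaBH4, EtOH, −30 °C) then gives racemic 10.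

**Further compounds**
F1 | step 9 | racemic trans-7-(tert-butyldimethylsilyloxy)-2-[4-(tert-butyldimethylsilyloxy)-3,5-bis(3-methylbut-2-en-1-yl)phenyl]-3-hydroxy-8-(3-methylbut-2-en-1-yl)chroman-4-one (both enantiomers, 1:1) | CC(C)=CCc1cc([C@H]2Oc3c(ccc(O[Si](C)(C)C(C)(C)C)c3CC=C(C)C)C(=O)[C@@H]2O)cc(CC=C(C)C)c1O[Si](C)(C)C(C)(C)C.CC(C)=CCc1cc([C@@H]2Oc3c(ccc(O[Si](C)(C)C(C)(C)C)c3CC=C(C)C)C(=O)[C@H]2O)cc(CC=C(C)C)c1O[Si](C)(C)C(C)(C)C
F2 | step 9 | (2S,3S)-7-(tert-butyldimethylsilyloxy)-2-[4-(tert-butyldimethylsilyloxy)-3,5-bis(3-methylbut-2-en-1-yl)phenyl]-8-(3-methylbut-2-en-1-yl)-4-oxochroman-3-yl acetate | CC(C)=CCc1cc([C@@H]2Oc3c(ccc(O[Si](C)(C)C(C)(C)C)c3CC=C(C)C)C(=O)[C@H]2OC(C)=O)cc(CC=C(C)C)c1O[Si](C)(C)C(C)(C)C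
F3 | step 6 | racemic ethyl 2-bromo-2-[4-(tert-butyldimethylsilyloxy)-3,5-bis(3-methylbut-2-en-1-yl)phenyl]acetate | CCOC(=O)C(Br)c1cc(CC=C(C)C)c(O[Si](C)(C)C(C)(C)C)c(CC=C(C)C)c1
F4 | step 5 | ethyl 2-[4-(tert-butyldimethylsilyloxy)-3,5-bis(3-methylbut-2-en-1-yl)phenyl]-2-oxoacetate | CCOC(=O)C(=O)c1cc(CC=C(C)C)c(O[Si](C)(C)C(C)(C)C)c(CC=C(C)C)c1
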